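**Remarks on the chemistry (assumptions)**

- The phenol oxygens are carried as methoxymethyl (MOM) ethers, not methyl ethers. MOM ethers fall under the same mild protic acid that ionises the triaryl carbinol, so unmasking and dehydration become one step. Methyl ethers would need strong Lewis acids, which threaten the benzylic alcohol and the alkyne.
- 1-Iodo-4-(methoxymethoxy)benzene, 1-bromo-4-(methoxymethoxy)benzene and 4-(methoxymethoxy)benzaldehyde are taken as purchasable; each is otherwise one step (MOMCl, i-Pr2NEt) from the 4-substituted phenol.
- Ring A numbering used throughout: C1 bears the methide (later carbinol or ketone) carbon, C2 the aryl group, C3 and C4 are CH, C5 bears the CH2O carbon, C6 the alkyne (earlier the carboxyl) carbon.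

## Analysis of the target

Selaginellin (24) is built on one benzene ring, ring A, with four contiguous carbon substituents. C1 bears the exocyclic methide carbon, C2 a 4-hydroxyphenyl group, C5 a hydroxymethyl group and C6 a (4-hydroxyphenyl)ethynyl group; C3 and C4 are unsubstituted. The methide carbon is double-bonded to a cyclohexa-2,5-dien-1-one ring and also carries a 4-hydroxyphenyl group, so this unit is the dehydrated form of a bis(4-hydroxyphenyl)carbinol. There is no stereocentre, and because the dienone ring is symmetric there is no double-bond isomerism. Rotation about the crowded aryl–aryl and aryl–methide bonds is hindered, but the structure defines no axis, so nothing stereochemical has to be controlled. The sensitive groups are the electrophilic quinone methide, three free phenols, a primary benzylic alcohol that strong Lewis acids turn into a halide, and a diaryl alkyne lying between two oxygen functions that can add across it under base or soft-metal catalysis. The difficulty is placing four different carbon groups in a fixed order on neighbouring ring positions, with the two largest (C1 and C6) side by side, and revealing the quinone methide only at the end. The strategy rests on C3 and C4, two adjacent CH positions flanked by carbon-bearing C2 and C5. Read as an aryne bond that has taken up two hydrogens, they trace ring A to a 1,3-diyne (C2–C3–C4–C5) and an alkyne (C6–C1), with the one-carbon groups on C5 and C6 joined as an ester tether.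

## Retrosynthetic reasoning

**24 to 22 (through 23).** The last bonds to be dealt with are not skeletal. The exocyclic C=C of the quinone methide results from ionisation of a triaryl carbinol and loss of a phenolic proton, so 24 is taken back to carbinol 23 and then to its fourfold methoxymethyl ether 22. Cutting here keeps the quinone methide and the free phenols out of every organometallic step. The forward reaction has to remove four acetals and dehydrate in one operation.

**22 to 21 and 1.** The C(sp)–C(aryl) bond on the outer side of the alkyne is cut, giving terminal alkyne 21 and aryl iodide 1. The inner bond, between C6 and the alkyne, is not cut, because that would need a leaving group at the most crowded ring position, between the triaryl carbinol and the hydroxymethyl group. With the outer cut the hindered partner is the alkyne, where steric demand is low. Iodide 1 also supplies the diyne aryl group, so no new building block is needed.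

**21 to 19 (through 20).** The terminal alkyne carbon is removed next: the alkyne is the one-carbon homologue of an aldehyde on C6. That aldehyde, 20, lies between two hydroxyl groups and exists as the cyclic hemiacetal 19, the partial-reduction product of a lactone. C6 then carries a carboxyl-level carbon, which is what an ester tether leaves behind.

**19 to 18 to 14 and 16.** Lactol 19 comes from lactone 18. In 18 the lactone oxygen sits on the triaryl carbinol carbon; cutting one of its two equivalent aryl bonds gives diaryl ketone 14 and aryl Grignard reagent 16 (from bromide 15). In 14 the carboxyl carbon on C6 is lactonised onto the C5 oxygen instead. The forward step must add the aryl group to the ketone and let the new tertiary alkoxide 17 take over the acyl group. This frees the C5 hydroxymethyl group and distinguishes the C5 and C6 one-carbon groups without a protecting-group step. The ketone, not the lactone, has to be attacked, as is usual for 2-aroylbenzoates.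

**14 to 12 (through 13).** Ring A is now opened. Cutting C1–C2 and C5–C6 and removing the hydrogens on C3 and C4 leads to aryne 13 and then to the acyclic triyne 12. This is the only pair of ring bonds whose cleavage turns all four substituents into ends of linear alkynes: the diyne carries the C2 aryl group and the C5 oxygenated carbon, the alkyne carries the C1 aroyl group and the C6 carboxyl carbon. Both rings, the full substitution pattern and the aromatic oxidation level then come from one thermal step, and no positional isomer is possible. The forward reaction has to cyclise and the aryne has to be reduced by the hydrogen-donating solvent before anything else traps it.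

**12 to 11 to 8 and 9 (through 10).** Ynone 12 comes from propargylic alcohol 11 by oxidation, and 11 from lithium acetylide 10 (from propiolate 8) and aldehyde 9 by cutting the alkyne–carbinol bond. The ketone is created one step before the cyclisation because the doubly activated alkyne is a strong Michael acceptor.

**8 to 6 and 7.** The ester C–O bond is cut to diynol 6 and acid 7; the acyl unit is the smallest one that supplies both the tether carbonyl and an alkyne.

**6 to 4 and 5, 4 to 3 to 1 and 2.** The central C(sp)–C(sp) bond of the diyne is cut to bromoalkyne 4 and alkynol 5. Heterocoupling of a bromoalkyne with a terminal alkyne is selective, whereas oxidative coupling of two terminal alkynes would give mixtures. Bromoalkyne 4 comes from silyl alkyne 3 by halodesilylation, and 3 from iodide 1 and alkyne 2 by aryl–alkyne coupling.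

## Alternatives that were turned down

**Alternative 1:** Ring A is kept intact and brought in as an aryne. The bonds C6–CH2 and C1–C(=O) are disconnected, which leads to the symmetric diketone A2 (1,3-bis(4-methoxyphenyl)propane-1,3-dione) and the C1≡C6 aryne released by fluoride from silyl triflate A3 (6-chloro-3-[(methoxymethoxy)methyl]-2-(trimethylsilyl)phenyl trifluoromethanesulfonate). In the forward step the central enolate carbon of A2 adds to C6, the C1 aryl anion closes onto the neighbouring ketone, and the four-membered alkoxide fragments to A1 (2-{3-chloro-2-(4-methoxybenzoyl)-6-[(methoxymethoxy)methyl]phenyl}-1-(4-methoxyphenyl)ethan-1-one), a net insertion into a C–C bond of A2.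
- For it: two C–C bonds form in one step at ordinary concentration. The CH2–C(=O)–aryl unit on C6 is a complete, masked arylethynyl group (enol sulfonate, then elimination). The symmetric diketone leaves no doubt about which acyl group migrates.
- Against it: the substituent order depends on the regiochemistry of addition to a 3,6-disubstituted aryne. Chlorine directs the nucleophile to C6, but the CH2OMOM group on C5 shields that carbon. A3 is itself a 1,2,3,4-tetrasubstituted benzene that needs its own regiocontrolled synthesis. The C2 aryl group must be added later by coupling a chloride wedged next to the aroyl or triaryl carbinol group. The two ketones of A1 stand in a 1,5-relationship, which invites cyclisation to a benzopyrylium ion under acid, and the enolisable one must be converted before an aryl nucleophile is added.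
- Comparison: on the arylethynyl group this plan is stronger than the chosen one, which spends two steps on it, and it needs no high dilution. The chosen strategy offers a ring A whose substituent order follows from connectivity alone, and it brings in the C2 aryl group with the diyne, so no coupling at a crowded ring position is needed.

**Alternative 2:** Ring A is built as a non-aromatic six-membered ring from cheap carbonyl compounds. The bonds C1–C2 and C4–C5 are disconnected to enal A5 ((E)-3-(4-methoxyphenyl)prop-2-enal) and diketone A6 (5-(benzyloxy)-1-(4-methoxyphenyl)pentane-1,3-dione). Under a secondary-amine catalyst the central carbon of A6 adds to the iminium ion of A5 (C1–C2), the α′-carbon then condenses with the aldehyde (C4–C5), and dehydration gives cyclohexenone A4 (trans-2-[(benzyloxy)methyl]-6-(4-methoxybenzoyl)-5-(4-methoxyphenyl)cyclohex-2-en-1-one).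
- For it: simple starting materials, catalytic conditions, normal concentration and no thermally sensitive polyyne. The C6 carbonyl becomes, after aromatisation, a phenol that can be activated for direct coupling with an arylalkyne.
- Against it: A4 is two hydrogens short of aromatic, so a dehydrogenation is required, and the two stereocentres are made only to be destroyed. The resulting ortho-acyl phenol is strongly hydrogen-bonded and its sulfonate sits between the aroyl and the benzyloxymethyl group, a poor site for cross-coupling. The benzyl ether cannot be removed by hydrogenolysis once the alkyne is present. Oxidation, activation, coupling, aryl addition and two different deprotections make the sequence after the key step longer.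
- Comparison: this plan is as strong or stronger in material throughput and in avoiding high dilution. The chosen strategy delivers ring A already aromatic, with both CH positions and all four substituents in place from a single step, and needs no redox correction of the ring.

**Alternative 3:** Only the alkyne is addressed. The C≡C unit is disconnected to the C6 diaryl ketone A8 ({6-({[tert-butyl(dimethyl)silyl]oxy}methyl)-2-[hydroxybis(4-methoxyphenyl)methyl]-3-(4-methoxyphenyl)phenyl}(4-methoxyphenyl)methanone) and one carbon from lithio(trimethylsilyl)diazomethane A9. A9 adds to the ketone, loss of silanolate and dinitrogen gives an alkylidene carbene, and a 1,2-aryl shift gives the diaryl alkyne A7 (bis(4-methoxyphenyl){3-[(tert-butyldimethylsilyloxy)methyl]-2-[(4-methoxyphenyl)ethynyl]-6-(4-methoxyphenyl)phenyl}methanol).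
- For it: no transition metal, a non-enolisable ketone, and one step from ketone to arylethynyl group where the chosen route needs two. Whichever aryl group migrates, the same alkyne results.
- Against it: the ketone in A8 is a benzophenone with both ortho positions substituted and a tertiary hydroxyl next door, so it is largely closed as a cyclic hemiketal and poorly accessible to a bulky silyl-substituted carbanion. The carbene is formed beside an O–H (or alkoxide) that can capture it in competition with the aryl shift. Above all, the plan does not say how the four contiguous substituents of ring A are assembled: A8 is as demanding as the core of the target.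
- Comparison: stronger in end-game step count, but it leaves the central problem open. The chosen strategy solves that problem and then uses two standard steps for the alkyne.

Key step: step 7

## Route

**Step 1**
Reactants: 1 1-iodo-4-(methoxymethoxy)benzene; 2 ethynyltrimethylsilane
Product: 3 trimethyl{[4-(methoxymethoxy)phenyl]ethynyl}silane
Conditions: PdCl2(PPh3)2 (2 mol%), CuI (4 mol%), Et3N, THF, rt
Reagents that add atoms: none
Why: Sonogashira coupling of an unhindered aryl iodide with a silyl-protected alkyne; the acetal ether is inert to amine and catalyst.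

**Step 2**
Reactants: 3 trimethyl{[4-(methoxymethoxy)phenyl]ethynyl}silane
Product: 4 1-(bromoethynyl)-4-(methoxymethoxy)benzene
Conditions: NBS, AgNO3 (10 mol%), acetone, rt, dark
Reagents that add atoms: N-bromosuccinimide, O=C1CCC(=O)N1Br
Why: Silver-catalysed bromodesilylation of an alkynylsilane: the silver acetylide formed by C–Si cleavage is brominated by NBS, giving the 1-bromoalkyne without isolating the terminal alkyne.

**Step 3**
Reactants: 4 1-(bromoethynyl)-4-(methoxymethoxy)benzene; 5 prop-2-yn-1-ol
Product: 6 5-[4-(methoxymethoxy)phenyl]penta-2,4-diyn-1-ol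
Conditions: CuCl (5 mol%), NH2OH·HCl, n-BuNH2 (30% aq.), Et2O, 0 °C to rt
Reagents that add atoms: none
Why: Cadiot–Chodkiewicz coupling of a bromoalkyne with a terminal alkyne gives the unsymmetrical 1,3-diyne selectively; hydroxylamine keeps the copper reduced and suppresses homocoupling.

**Step 4**
Reactants: 6 5-[4-(methoxymethoxy)phenyl]penta-2,4-diyn-1-ol; 7 prop-2-ynoic acid
Product: 8 5-[4-(methoxymethoxy)phenyl]penta-2,4-diyn-1-yl prop-2-ynoate
Conditions: DCC, DMAP (5 mol%), CH2Cl2, –20 to 0 °C
Reagents that add atoms: none
Why: Steglich esterification of a primary propargylic alcohol; low temperature and only catalytic DMAP limit conjugate addition to the propiolate.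

**Step 5**
Reactants: 8 5-[4-(methoxymethoxy)phenyl]penta-2,4-diyn-1-yl prop-2-ynoate; 9 4-(methoxymethoxy)benzaldehyde
Product: 11 racemic 5-[4-(methoxymethoxy)phenyl]penta-2,4-diyn-1-yl 4-hydroxy-4-[4-(methoxymethoxy)phenyl]but-2-ynoate, via lithium acetylide 10 (not isolated)
Conditions: LiN(SiMe3)2, THF, –78 °C; then 9; then AcOH, –78 °C
Reagents that add atoms: none
Why: Deprotonation of a propiolate ester at its terminal C–H (far more acidic than the propargylic CH2) and 1,2-addition of the lithium acetylide to an aromatic aldehyde, quenched cold so the alkoxide cannot attack the ester. The new carbinol centre is racemic and is removed in step 6.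

**Step 6**
Reactants: 11 racemic 5-[4-(methoxymethoxy)phenyl]penta-2,4-diyn-1-yl 4-hydroxy-4-[4-(methoxymethoxy)phenyl]but-2-ynoate
Product: 12 5-[4-(methoxymethoxy)phenyl]penta-2,4-diyn-1-yl 4-[4-(methoxymethoxy)phenyl]-4-oxobut-2-ynoate
Conditions: Dess–Martin periodinane, CH2Cl2, 0 °C to rt
Reagents that add atoms: none
Why: Dess–Martin oxidation of a benzylic, propargylic alcohol is fast under neutral, non-nucleophilic conditions that the electrophilic ynone tolerates. The triyne is used at once.

**Step 7**
Reactants: 12 5-[4-(methoxymethoxy)phenyl]penta-2,4-diyn-1-yl 4-[4-(methoxymethoxy)phenyl]-4-oxobut-2-ynoate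
Product: 14 7-[4-(methoxymethoxy)benzoyl]-6-[4-(methoxymethoxy)phenyl]-2-benzofuran-1(3H)-one, via aryne 13 (not isolated)
Conditions: cyclooctane (0.005 M), 130 °C, Ar
Reagents that add atoms: none
Why: The 1,3-diyne and the alkyne, held by the three-atom ester tether, undergo a thermal intramolecular hexadehydro-Diels–Alder reaction; the alkyne carries a carbonyl group on each side, which lowers the barrier of what is most likely a stepwise, diradical bond formation that starts at the tether-proximal carbons. The lactone closes as a five-membered ring through the C5–C6 bond, and ring A closes as a six-membered ring through the C1–C2 bond, a formal [4+2] cycloaddition that leaves aryne 13 with its strained bond at C3≡C4. The aryne then takes two vicinal, nearly eclipsed hydrogens from cyclooctane in a concerted double hydrogen transfer, giving the two ring CH positions and (Z)-cyclooctene. Both events are the known behaviour of ester-tethered triynes heated in cycloalkane solvents. No stereocentre is formed. Regiochemistry needs no control beyond the tether: only one pairing of the diyne ends with the alkyne carbons is within reach, so the lactone carbonyl must end on C6 and the aroyl group on C1, and adding two hydrogens to the aryne raises no regiochemical question. The selectivity that matters is chemoselective capture of the aryne; high dilution in the neat hydrogen donor lets the solvent outcompete aryl ether rings, acetal oxygens and carbonyl groups of other molecules, and nothing within 13 can reach C3 or C4.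

**Step 8**
Reactants: 14 7-[4-(methoxymethoxy)benzoyl]-6-[4-(methoxymethoxy)phenyl]-2-benzofuran-1(3H)-one; 15 1-bromo-4-(methoxymethoxy)benzene
Product: 18 7-(hydroxymethyl)-3,3,4-tris[4-(methoxymethoxy)phenyl]-2-benzofuran-1(3H)-one, via arylmagnesium bromide 16 (not isolated), via bromomagnesium alkoxide 17 (not isolated)
Conditions: 15, Mg, THF, rt; then 14, THF, –40 to 20 °C; then H2O
Reagents that add atoms: none
Why: Grignard addition to the ketone of a 2-aroylbenzoate-type substrate, followed by acyl transfer: the tertiary alkoxide attacks the neighbouring lactone carbonyl in a five-membered mode and expels the less basic primary alkoxide, giving the 3,3-diarylphthalide and freeing the C5 hydroxymethyl group. The step tolerates the lactone isomer too, since both lactones reduce to the same hydroxy aldehyde in step 9.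

**Step 9**
Reactants: 18 7-(hydroxymethyl)-3,3,4-tris[4-(methoxymethoxy)phenyl]-2-benzofuran-1(3H)-one
Product: 19 7-(hydroxymethyl)-3,3,4-tris[4-(methoxymethoxy)phenyl]-1,3-dihydro-2-benzofuran-1-ol
Conditions: i-Bu2AlH (2.3 equiv), CH2Cl2, –78 °C; then aq. potassium sodium tartrate
Reagents that add atoms: none
Why: Partial reduction of a lactone to the lactol: one equivalent of hydride is consumed by the free hydroxyl, and the tetrahedral aluminium lactolate is stable at –78 °C. The hemiacetal carbon is a new, racemic and uncontrolled stereocentre that equilibrates by ring–chain tautomerism and disappears in step 10.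

**Step 10**
Reactants: 19 7-(hydroxymethyl)-3,3,4-tris[4-(methoxymethoxy)phenyl]-1,3-dihydro-2-benzofuran-1-ol
Product: 21 {2-ethynyl-3-(hydroxymethyl)-6-[4-(methoxymethoxy)phenyl]phenyl}bis[4-(methoxymethoxy)phenyl]methanol, via hydroxy aldehyde 20 (not isolated)
Conditions: dimethyl (1-diazo-2-oxopropyl)phosphonate, K2CO3, MeOH, rt
Reagents that add atoms: dimethyl (1-diazo-2-oxopropyl)phosphonate, CC(=O)C(=[N+]=[N-])P(=O)(OC)OC
Why: Ohira–Bestmann (Seyferth–Gilbert) homologation, which works on lactols through their open hydroxy aldehyde form: the diazomethylphosphonate anion made by methanolysis adds to the aldehyde, loss of phosphate and dinitrogen gives an alkylidene carbene, and a fast 1,2-hydrogen shift gives the terminal alkyne. Ortho-ethynyl benzylic alcohols are stable to K2CO3 in methanol at room temperature.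

**Step 11**
Reactants: 21 {2-ethynyl-3-(hydroxymethyl)-6-[4-(methoxymethoxy)phenyl]phenyl}bis[4-(methoxymethoxy)phenyl]methanol; 1 1-iodo-4-(methoxymethoxy)benzene
Product: 22 {3-(hydroxymethyl)-6-[4-(methoxymethoxy)phenyl]-2-{[4-(methoxymethoxy)phenyl]ethynyl}phenyl}bis[4-(methoxymethoxy)phenyl]methanol
Conditions: Pd(PPh3)4 (5 mol%), CuI (5 mol%), Et3N, THF, rt to 40 °C
Reagents that add atoms: none
Why: Sonogashira coupling in which the hindered partner is the alkyne and the aryl iodide is unhindered, so oxidative addition to zerovalent palladium and transfer of the alkynyl group are not impeded. Free hydroxyl groups are tolerated, and the mild temperature keeps the neighbouring oxygens from adding to the alkyne.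

**Step 12**
Reactants: 22 {3-(hydroxymethyl)-6-[4-(methoxymethoxy)phenyl]-2-{[4-(methoxymethoxy)phenyl]ethynyl}phenyl}bis[4-(methoxymethoxy)phenyl]methanol
Product: 24 selaginellin: 4-[{3-(hydroxymethyl)-6-(4-hydroxyphenyl)-2-[(4-hydroxyphenyl)ethynyl]phenyl}(4-hydroxyphenyl)methylidene]cyclohexa-2,5-dien-1-one, via tetraphenol carbinol 23 (not isolated)
Conditions: HCl (3 M aq.), MeOH/THF, rt to 40 °C; work-up at pH 7
Reagents that add atoms: none
Why: Acid-catalysed acetal exchange removes the four MOM groups as dimethoxymethane, and the same acid ionises the doubly para-oxygenated triaryl carbinol; at neutral pH the carbenium ion loses a phenolic proton to give the quinone methide. The two aryl groups on that carbon are equivalent, so no isomer issue arises, and cyclisation of the cation onto the ortho alkyne would need a small-ring vinyl cation and is not expected.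

## Compound list

1 | 1-iodo-4-(methoxymethoxy)benzene | COCOc1ccc(I)cc1 | starting material
2 | ethynyltrimethylsilane | C#C[Si](C)(C)C | starting material
3 | trimethyl{[4-(methoxymethoxy)phenyl]ethynyl}silane | COCOc1ccc(cc1)C#C[Si](C)(C)C | intermediate
4 | 1-(bromoethynyl)-4-(methoxymethoxy)benzene | COCOc1ccc(cc1)C#CBr | intermediate
5 | prop-2-yn-1-ol | OCC#C | starting material
6 | 5-[4-(methoxymethoxy)phenyl]penta-2,4-diyn-1-ol | COCOc1ccc(cc1)C#CC#CCO | intermediate
7 | prop-2-ynoic acid | OC(=O)C#C | starting material
8 | 5-[4-(methoxymethoxy)phenyl]penta-2,4-diyn-1-yl prop-2-ynoate | COCOc1ccc(cc1)C#CC#CCOC(=O)C#C | intermediate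
9 | 4-(methoxymethoxy)benzaldehyde | COCOc1ccc(C=O)cc1 | starting material
10 | lithium acetylide of 8 (formed in the flask, not isolated) | COCOc1ccc(cc1)C#CC#CCOC(=O)C#C[Li] | intermediate
11 | racemic 5-[4-(methoxymethoxy)phenyl]penta-2,4-diyn-1-yl 4-hydroxy-4-[4-(methoxymethoxy)phenyl]but-2-ynoate | COCOc1ccc(cc1)C#CC#CCOC(=O)C#CC(O)c1ccc(OCOC)cc1 | intermediate
12 | 5-[4-(methoxymethoxy)phenyl]penta-2,4-diyn-1-yl 4-[4-(methoxymethoxy)phenyl]-4-oxobut-2-ynoate | COCOc1ccc(cc1)C#CC#CCOC(=O)C#CC(=O)c1ccc(OCOC)cc1 | intermediate
13 | 4,5-didehydro-7-[4-(methoxymethoxy)benzoyl]-6-[4-(methoxymethoxy)phenyl]-2-benzofuran-1(3H)-one (aryne, not isolated) | O=C1OCC2=C1C(C(=O)c3ccc(OCOC)cc3)=C(c4ccc(OCOC)cc4)C#C2 | intermediate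
14 | 7-[4-(methoxymethoxy)benzoyl]-6-[4-(methoxymethoxy)phenyl]-2-benzofuran-1(3H)-one | COCOc1ccc(cc1)C(=O)c1c(-c2ccc(OCOC)cc2)ccc2COC(=O)c12 | intermediate
15 | 1-bromo-4-(methoxymethoxy)benzene | COCOc1ccc(Br)cc1 | starting material
16 | [4-(methoxymethoxy)phenyl]magnesium bromide (formed in the flask, not isolated) | COCOc1ccc([Mg]Br)cc1 | intermediate
17 | bromomagnesium alkoxide of 7-{hydroxybis[4-(methoxymethoxy)phenyl]methyl}-6-[4-(methoxymethoxy)phenyl]-2-benzofuran-1(3H)-one (not isolated) | COCOc1ccc(cc1)C(O[Mg]Br)(c1ccc(OCOC)cc1)c1c(-c2ccc(OCOC)cc2)ccc2COC(=O)c12 | intermediate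
18 | 7-(hydroxymethyl)-3,3,4-tris[4-(methoxymethoxy)phenyl]-2-benzofuran-1(3H)-one | O=C1OC(c2ccc(OCOC)cc2)(c2ccc(OCOC)cc2)c2c(-c3ccc(OCOC)cc3)ccc(CO)c12 | intermediate
19 | 7-(hydroxymethyl)-3,3,4-tris[4-(methoxymethoxy)phenyl]-1,3-dihydro-2-benzofuran-1-ol (racemic hemiacetal, ring–chain tautomers) | OC1OC(c2ccc(OCOC)cc2)(c2ccc(OCOC)cc2)c2c(-c3ccc(OCOC)cc3)ccc(CO)c12 | intermediate
20 | 2-{hydroxybis[4-(methoxymethoxy)phenyl]methyl}-6-(hydroxymethyl)-3-[4-(methoxymethoxy)phenyl]benzaldehyde (open form of 19, not isolated) | O=Cc1c(CO)ccc(-c2ccc(OCOC)cc2)c1C(O)(c1ccc(OCOC)cc1)c1ccc(OCOC)cc1 | intermediate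
21 | {2-ethynyl-3-(hydroxymethyl)-6-[4-(methoxymethoxy)phenyl]phenyl}bis[4-(methoxymethoxy)phenyl]methanol | C#Cc1c(CO)ccc(-c2ccc(OCOC)cc2)c1C(O)(c1ccc(OCOC)cc1)c1ccc(OCOC)cc1 | intermediate
22 | {3-(hydroxymethyl)-6-[4-(methoxymethoxy)phenyl]-2-{[4-(methoxymethoxy)phenyl]ethynyl}phenyl}bis[4-(methoxymethoxy)phenyl]methanol | OCc1ccc(-c2ccc(OCOC)cc2)c(C(O)(c2ccc(OCOC)cc2)c2ccc(OCOC)cc2)c1C#Cc1ccc(OCOC)cc1 | intermediate
23 | {3-(hydroxymethyl)-6-(4-hydroxyphenyl)-2-[(4-hydroxyphenyl)ethynyl]phenyl}bis(4-hydroxyphenyl)methanol (present in acid as its carbenium ion, not isolated) | OCc1ccc(-c2ccc(O)cc2)c(C(O)(c2ccc(O)cc2)c2ccc(O)cc2)c1C#Cc1ccc(O)cc1 | intermediate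
24 | selaginellin, 4-[{3-(hydroxymethyl)-6-(4-hydroxyphenyl)-2-[(4-hydroxyphenyl)ethynyl]phenyl}(4-hydroxyphenyl)methylidene]cyclohexa-2,5-dien-1-one (no stereocentre) | O=C1C=CC(=C(c2ccc(O)cc2)c2c(-c3ccc(O)cc3)ccc(CO)c2C#Cc2ccc(O)cc2)C=C1 | target

## Step count and uncertain steps

Total step count: 12. Longest linear sequence: 12 steps (1 to 24; the route is linear, and 2, 5, 7, 9 and 15 enter as purchased reagents).

**Step 7 (key step).** The aryne may be captured by aryl ether rings, acetal oxygens or carbonyl groups of other substrate or product molecules instead of the solvent. The electron-poor ynone may also oligomerise before it cyclises. Both become more likely if the polar triyne dissolves poorly in cyclooctane and concentration or co-solvents have to be raised. Fallback, from 1 back to 14: replace the diyne by an enyne so that no aryne needs to be reduced. Sonogashira coupling of 1 with purchased (E)-pent-2-en-4-yn-1-ol (PdCl2(PPh3)2, CuI, Et3N) should give (2E)-5-[4-(methoxymethoxy)phenyl]pent-2-en-4-yn-1-ol F1. Esterification with 7 as in step 4 gives (2E)-5-[4-(methoxymethoxy)phenyl]pent-2-en-4-yn-1-yl prop-2-ynoate F2. Addition to 9 as in step 5 gives racemic (2E)-5-[4-(methoxymethoxy)phenyl]pent-2-en-4-yn-1-yl 4-hydroxy-4-[4-(methoxymethoxy)phenyl]but-2-ynoate F3, and oxidation as in step 6 gives (2E)-5-[4-(methoxymethoxy)phenyl]pent-2-en-4-yn-1-yl 4-[4-(methoxymethoxy)phenyl]-4-oxobut-2-ynoate F4. Heating F4 in toluene in a sealed vessel (150–180 °C, with 2,6-di-tert-butyl-4-methylphenol as proton shuttle) should bring about the intramolecular dehydro-Diels–Alder reaction of the enyne with the activated alkyne. The strained cyclic allene aromatises by hydrogen shift from C5 to C3 and gives 14 directly, with both ring hydrogens supplied by the substrate.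

**Step 8.** The Grignard reagent may attack the lactone carbonyl instead of the ketone, which is crowded on both sides and deactivated by its para-alkoxy group; a second addition to the new lactone or incomplete acyl transfer is also possible. Fallback, from 8 back to 18: install the two aryl groups before the cyclisation. Bis[4-(methoxymethoxy)phenyl]methanone F5 (from 4,4′-dihydroxybenzophenone, MOMCl, i-Pr2NEt) is treated with lithium acetylide 10, made from 8 as in step 5, to give 5-[4-(methoxymethoxy)phenyl]penta-2,4-diyn-1-yl 4-hydroxy-4,4-bis[4-(methoxymethoxy)phenyl]but-2-ynoate F6. Heating F6 in dilute cyclooctane as in step 7, at somewhat higher temperature because only the ester activates the alkyne, should give 7-{hydroxybis[4-(methoxymethoxy)phenyl]methyl}-6-[4-(methoxymethoxy)phenyl]-2-benzofuran-1(3H)-one F7. Acyl transfer with catalytic K2CO3 or DBU then gives 18.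

**Step 9.** Reduction may run on to the triol if the aluminium lactolate opens, helped by the neighbouring aluminium alkoxide, or may stall at the hindered carbonyl. Fallback, from 18 back to 24: remove the free hydroxyl first. Silylation (TBSCl, imidazole, DMF) gives 7-({[tert-butyl(dimethyl)silyl]oxy}methyl)-3,3,4-tris[4-(methoxymethoxy)phenyl]-2-benzofuran-1(3H)-one F8. Reduction with one equivalent of i-Bu2AlH gives 7-({[tert-butyl(dimethyl)silyl]oxy}methyl)-3,3,4-tris[4-(methoxymethoxy)phenyl]-1,3-dihydro-2-benzofuran-1-ol F9. Homologation as in step 10 gives {3-({[tert-butyl(dimethyl)silyl]oxy}methyl)-2-ethynyl-6-[4-(methoxymethoxy)phenyl]phenyl}bis[4-(methoxymethoxy)phenyl]methanol F10. Coupling with 1 as in step 11 gives {3-({[tert-butyl(dimethyl)silyl]oxy}methyl)-6-[4-(methoxymethoxy)phenyl]-2-{[4-(methoxymethoxy)phenyl]ethynyl}phenyl}bis[4-(methoxymethoxy)phenyl]methanol F11. The acid of step 12 removes the primary silyl ether together with the acetals and gives 24, at the cost of one extra step.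

**Step 10.** Homologation may be slow because the aldehyde is largely masked as two cyclic hemiacetals and both its ortho positions are substituted. On long reaction times a neighbouring alkoxide may add to the new alkyne. Fallback, from 19 back to 21: a Wittig reaction, which opens lactols reliably. Excess ylide from Ph3P(CH2Cl)Cl and NaN(SiMe3)2 in THF should convert 19 into {2-(2-chloroethenyl)-3-(hydroxymethyl)-6-[4-(methoxymethoxy)phenyl]phenyl}bis[4-(methoxymethoxy)phenyl]methanol F12 as an E/Z mixture. Dehydrochlorination with excess LiN(i-Pr)2 in THF at –78 to 0 °C then gives 21.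

**Step 12.** Under acid the hydroxymethyl oxygen, water or methanol may add across the electron-rich diaryl alkyne, and methanol may stay bound to the carbenium ion if cleavage has to be forced. Fallback, from 21 back to 24: deprotect first and couple last. The same acid applied to 21, whose terminal alkyne is not electron-rich, should give 4-[{2-ethynyl-3-(hydroxymethyl)-6-(4-hydroxyphenyl)phenyl}(4-hydroxyphenyl)methylidene]cyclohexa-2,5-dien-1-one F13. Sonogashira coupling of F13 with purchased 4-iodophenol (Pd(PPh3)4, CuI, Et3N) gives 24; under the amine the quinone methide is present as its delocalised phenolate and is not electrophilic.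

## Further compounds

F1 | step 7 | (2E)-5-[4-(methoxymethoxy)phenyl]pent-2-en-4-yn-1-ol | COCOc1ccc(cc1)C#C/C=C/CO
F2 | step 7 | (2E)-5-[4-(methoxymethoxy)phenyl]pent-2-en-4-yn-1-yl prop-2-ynoate | COCOc1ccc(cc1)C#C/C=C/COC(=O)C#C
F3 | step 7 | racemic (2E)-5-[4-(methoxymethoxy)phenyl]pent-2-en-4-yn-1-yl 4-hydroxy-4-[4-(methoxymethoxy)phenyl]but-2-ynoate | COCOc1ccc(cc1)C#C/C=C/COC(=O)C#CC(O)c1ccc(OCOC)cc1
F4 | step 7 | (2E)-5-[4-(methoxymethoxy)phenyl]pent-2-en-4-yn-1-yl 4-[4-(methoxymethoxy)phenyl]-4-oxobut-2-ynoate | COCOc1ccc(cc1)C#C/C=C/COC(=O)C#CC(=O)c1ccc(OCOC)cc1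
F5 | step 8 | bis[4-(methoxymethoxy)phenyl]methanone | COCOc1ccc(cc1)C(=O)c1ccc(OCOC)cc1
F6 | step 8 | 5-[4-(methoxymethoxy)phenyl]penta-2,4-diyn-1-yl 4-hydroxy-4,4-bis[4-(methoxymethoxy)phenyl]but-2-ynoate | COCOc1ccc(cc1)C#CC#CCOC(=O)C#CC(O)(c1ccc(OCOC)cc1)c1ccc(OCOC)cc1
F7 | step 8 | 7-{hydroxybis[4-(methoxymethoxy)phenyl]methyl}-6-[4-(methoxymethoxy)phenyl]-2-benzofuran-1(3H)-one | COCOc1ccc(cc1)C(O)(c1ccc(OCOC)cc1)c1c(-c2ccc(OCOC)cc2)ccc2COC(=O)c12
F8 | step 9 | 7-({[tert-butyl(dimethyl)silyl]oxy}methyl)-3,3,4-tris[4-(methoxymethoxy)phenyl]-2-benzofuran-1(3H)-one | CC(C)(C)[Si](C)(C)OCc1ccc(-c2ccc(OCOC)cc2)c2c1C(=O)OC2(c1ccc(OCOC)cc1)c1ccc(OCOC)cc1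
F9 | step 9 | 7-({[tert-butyl(dimethyl)silyl]oxy}methyl)-3,3,4-tris[4-(methoxymethoxy)phenyl]-1,3-dihydro-2-benzofuran-1-ol (racemic hemiacetal) | CC(C)(C)[Si](C)(C)OCc1ccc(-c2ccc(OCOC)cc2)c2c1C(O)OC2(c1ccc(OCOC)cc1)c1ccc(OCOC)cc1
F10 | step 9 | {3-({[tert-butyl(dimethyl)silyl]oxy}methyl)-2-ethynyl-6-[4-(methoxymethoxy)phenyl]phenyl}bis[4-(methoxymethoxy)phenyl]methanol | CC(C)(C)[Si](C)(C)OCc1ccc(-c2ccc(OCOC)cc2)c(C(O)(c2ccc(OCOC)cc2)c2ccc(OCOC)cc2)c1C#C
F11 | step 9 | {3-({[tert-butyl(dimethyl)silyl]oxy}methyl)-6-[4-(methoxymethoxy)phenyl]-2-{[4-(methoxymethoxy)phenyl]ethynyl}phenyl}bis[4-(methoxymethoxy)phenyl]methanol | CC(C)(C)[Si](C)(C)OCc1ccc(-c2ccc(OCOC)cc2)c(C(O)(c2ccc(OCOC)cc2)c2ccc(OCOC)cc2)c1C#Cc1ccc(OCOC)cc1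
F12 | step 10 | {2-(2-chloroethenyl)-3-(hydroxymethyl)-6-[4-(methoxymethoxy)phenyl]phenyl}bis[4-(methoxymethoxy)phenyl]methanol (E/Z mixture) | ClC=Cc1c(CO)ccc(-c2ccc(OCOC)cc2)c1C(O)(c1ccc(OCOC)cc1)c1ccc(OCOC)cc1
F13 | step 12 | 4-[{2-ethynyl-3-(hydroxymethyl)-6-(4-hydroxyphenyl)phenyl}(4-hydroxyphenyl)methylidene]cyclohexa-2,5-dien-1-one | O=C1C=CC(=C(c2ccc(O)cc2)c2c(-c3ccc(O)cc3)ccc(CO)c2C#C)C=C1
A1 | alternative 1 | 2-{3-chloro-2-(4-methoxybenzoyl)-6-[(methoxymethoxy)methyl]phenyl}-1-(4-methoxyphenyl)ethan-1-one | COCOCc1ccc(Cl)c(C(=O)c2ccc(OC)cc2)c1CC(=O)c1ccc(OC)cc1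
A2 | alternative 1 | 1,3-bis(4-methoxyphenyl)propane-1,3-dione | COc1ccc(cc1)C(=O)CC(=O)c1ccc(OC)cc1
A3 | alternative 1 | 6-chloro-3-[(methoxymethoxy)methyl]-2-(trimethylsilyl)phenyl trifluoromethanesulfonate | COCOCc1ccc(Cl)c(OS(=O)(=O)C(F)(F)F)c1[Si](C)(C)C
A4 | alternative 2 | trans-2-[(benzyloxy)methyl]-6-(4-methoxybenzoyl)-5-(4-methoxyphenyl)cyclohex-2-en-1-one | O=C1C(COCc2ccccc2)=CC[C@H](c2ccc(OC)cc2)[C@H]1C(=O)c1ccc(OC)cc1
A5 | alternative 2 | (E)-3-(4-methoxyphenyl)prop-2-enal | COc1ccc(/C=C/C=O)cc1
A6 | alternative 2 | 5-(benzyloxy)-1-(4-methoxyphenyl)pentane-1,3-dione | COc1ccc(cc1)C(=O)CC(=O)CCOCc1ccccc1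
A7 | alternative 3 | bis(4-methoxyphenyl){3-[(tert-butyldimethylsilyloxy)methyl]-2-[(4-methoxyphenyl)ethynyl]-6-(4-methoxyphenyl)phenyl}methanol | CC(C)(C)[Si](C)(C)OCc1ccc(-c2ccc(OC)cc2)c(C(O)(c2ccc(OC)cc2)c2ccc(OC)cc2)c1C#Cc1ccc(OC)cc1
A8 | alternative 3 | {6-({[tert-butyl(dimethyl)silyl]oxy}methyl)-2-[hydroxybis(4-methoxyphenyl)methyl]-3-(4-methoxyphenyl)phenyl}(4-methoxyphenyl)methanone | CC(C)(C)[Si](C)(C)OCc1ccc(-c2ccc(OC)cc2)c(C(O)(c2ccc(OC)cc2)c2ccc(OC)cc2)c1C(=O)c1ccc(OC)cc1
A9 | alternative 3 | lithio(trimethylsilyl)diazomethane | [Li]C(=[N+]=[N-])[Si](C)(C)C
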